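**Retrosynthetic overview**

1. The target is the desilylated form of a flavanone whose rings A and B are bought as benzenoid building blocks (5-methoxyresorcinol and 4-hydroxy-2-methoxybenzoic acid). Ring C, the pyranone ring O1–C2–C3–C4–C4a–C8a, is formed last.
2. Key disconnection C3–C4: ring C is closed by an enantioselective Rh-catalysed intramolecular hydroacylation. The A-ring aldehyde carbon (C4) bonds to the CH2 terminus (C3) of an aryl 1-arylvinyl ether while the aldehyde hydrogen goes to C2, so ring closure and the C2 stereocentre come from one isomerisation.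
3. Enabling feature: C3 of ring C is an unsubstituted CH2 between the C4 ketone (on C4a) and C2, and C2 carries exactly one H besides O1 (on C8a, ortho to C4a) and the B-ring aryl. The pair C2–H / C3–C4 is therefore the formal adduct of an aldehyde C–H across a 1,1-disubstituted enol ether C2=C3 that has no allylic hydrogen.
4. The enol ether comes from Tebbe methylenation of the aryl ester between the A-ring phenol and the B-ring acid, and the aldehyde from Br/Li exchange and formylation. The A ring is elaborated by two directed ortho-metalations of bis-MOM 5-methoxyresorcinol (iodide, then bromide) and an sp3–sp2 Negishi coupling with the side-chain iodide.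
5. The side-chain stereocentre comes from a deconjugative Evans alkylation of an N-senecioyl oxazolidinone with prenyl bromide. Chemoselective epoxidation and hydride opening turn the prenyl group into the tertiary alcohol.

Key step: step 17

Abbreviations in names: MOMO = methoxymethoxy, TESO = triethylsilyloxy, TBSO = tert-butyldimethylsilyloxy.

Remark: the sense of induction of the chiral bisphosphine in step 17 cannot be assigned beforehand; the ligand antipode that delivers hydride to the Re face of C2 (2S) is the one to be used.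

**Route**

Step 1
Reactants: 1 (4S)-4-benzyl-1,3-oxazolidin-2-one; 2 3-methylbut-2-enoyl chloride
Product: 4 (4S)-4-benzyl-3-(3-methylbut-2-enoyl)-1,3-oxazolidin-2-one, via N-lithio oxazolidinone 3 (not isolated)
Conditions: n-BuLi, THF, −78 °C; then 2, −78 to 0 °C
Reagents that add atoms: none
Why: N-acylation of the lithiated auxiliary by the acid chloride; the auxiliary stereocentre is not touched.

Step 2
Reactants: 4 (4S)-4-benzyl-3-(3-methylbut-2-enoyl)-1,3-oxazolidin-2-one; 5 1-bromo-3-methylbut-2-ene (prenyl bromide)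
Product: 7 (4S)-4-benzyl-3-[(2S)-5-methyl-2-(prop-1-en-2-yl)hex-4-enoyl]-1,3-oxazolidin-2-one, via sodium dienolate 6 (not isolated)
Conditions: NaN(SiMe3)2, THF, −78 °C; then 5, −78 to −30 °C
Reagents that add atoms: none
Why: Evans alkylation in its deconjugative form: γ-deprotonation gives the chelated Z-dienolate, which should be alkylated at the α-carbon on the face opposite the benzyl group, setting the (2S) centre (the later 2R side-chain centre) and creating the isopropenyl group.

Step 3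
Reactants: 7 (4S)-4-benzyl-3-[(2S)-5-methyl-2-(prop-1-en-2-yl)hex-4-enoyl]-1,3-oxazolidin-2-one
Product: 8 (4S)-4-benzyl-3-{(2S)-2-[(3,3-dimethyloxiran-2-yl)methyl]-3-methylbut-3-enoyl}-1,3-oxazolidin-2-one (both epimers at the oxirane carbon)
Conditions: mCPBA (1.05 equiv), NaHCO3, CH2Cl2, 0 °C
Reagents that add atoms: 3-chloroperoxybenzoic acid (mCPBA), O=C(OO)c1cccc(Cl)c1
Why: Prilezhaev epoxidation should be chemoselective for the more electron-rich trisubstituted alkene over the 1,1-disubstituted alkene next to the acyl-bearing carbon; the oxirane CH configuration is irrelevant because that carbon becomes CH2 in step 4.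

Step 4
Reactants: 8 (4S)-4-benzyl-3-{(2S)-2-[(3,3-dimethyloxiran-2-yl)methyl]-3-methylbut-3-enoyl}-1,3-oxazolidin-2-one
Product: 9 (2S)-5-methyl-2-(prop-1-en-2-yl)hexane-1,5-diol
Conditions: LiAlH4, THF, 0 to 40 °C; aq. NaOH work-up
Reagents that add atoms: none
Why: hydride reduction cleaves the N-acyl bond to the primary alcohol and opens the trisubstituted epoxide at its less substituted carbon to the tertiary alcohol; once the acyl group is reduced the stereocentre is no longer α to a carbonyl.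

Step 5
Reactants: 9 (2S)-5-methyl-2-(prop-1-en-2-yl)hexane-1,5-diol
Product: 10 (5S)-6-iodo-2-methyl-5-(prop-1-en-2-yl)hexan-2-ol
Conditions: PPh3, imidazole, I2, CH2Cl2, 0 °C
Reagents that add atoms: iodine, [I][I]
Why: Appel reaction (iodide variant): only the primary hydroxyl is activated and displaced by iodide in an SN2 step, leaving the hindered tertiary alcohol and the stereocentre untouched.

Step 6
Reactants: 10 (5S)-6-iodo-2-methyl-5-(prop-1-en-2-yl)hexan-2-ol
Product: 11 triethyl{[(5S)-6-iodo-2-methyl-5-(prop-1-en-2-yl)hexan-2-yl]oxy}silane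
Conditions: Et3SiOTf, 2,6-lutidine, CH2Cl2, −78 to 0 °C
Reagents that add atoms: triethylsilyl trifluoromethanesulfonate, CC[Si](CC)(CC)OS(=O)(=O)C(F)(F)F
Why: silylation of the tertiary alcohol with the reactive silyl triflate removes the acidic proton before the organometallic steps.

Step 7
Reactants: 12 5-methoxybenzene-1,3-diol (5-methoxyresorcinol)
Product: 13 1-methoxy-3,5-bis(methoxymethoxy)benzene
Conditions: MOMCl, i-Pr2NEt, CH2Cl2, 0 °C to rt
Reagents that add atoms: chloromethyl methyl ether, COCCl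
Why: O-alkylation of both phenols installs two acetal ethers that serve as directing groups for ortho-lithiation.

Step 8
Reactants: 13 1-methoxy-3,5-bis(methoxymethoxy)benzene
Product: 15 2-iodo-5-methoxy-1,3-bis(methoxymethoxy)benzene, via aryllithium 14 (not isolated)
Conditions: n-BuLi, THF, 0 °C; then I2, −78 °C to rt
Reagents that add atoms: iodine, [I][I]
Why: directed ortho-metalation: the C–H between the two MOM ethers is the only one activated by two of the stronger directing groups (MOM over OMe), and iodinolysis should give the symmetric aryl iodide.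

Step 9
Reactants: 11 triethyl{[(5S)-6-iodo-2-methyl-5-(prop-1-en-2-yl)hexan-2-yl]oxy}silane; 15 2-iodo-5-methoxy-1,3-bis(methoxymethoxy)benzene
Product: 17 triethyl{[(5R)-6-[4-methoxy-2,6-bis(MOMO)phenyl]-2-methyl-5-(prop-1-en-2-yl)hexan-2-yl]oxy}silane, via alkylzinc iodide 16 (not isolated)
Conditions: Zn (activated with BrCH2CH2Br, Me3SiCl), LiCl, THF, 40 °C; then 15, Pd(OAc)2 (cat.), SPhos (cat.), THF, 50 °C
Reagents that add atoms: none
Why: Negishi sp3–sp2 coupling: zinc inserts into the primary C–I bond and the bulky electron-rich biarylphosphine favours reductive elimination at the doubly ortho-substituted aryl over β-hydride elimination; the stereocentre is β to zinc and not involved (the descriptor changes from S to R only by priority).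

Step 10
Reactants: 17 triethyl{[(5R)-6-[4-methoxy-2,6-bis(MOMO)phenyl]-2-methyl-5-(prop-1-en-2-yl)hexan-2-yl]oxy}silane
Product: 19 {[(5R)-6-[3-bromo-4-methoxy-2,6-bis(MOMO)phenyl]-2-methyl-5-(prop-1-en-2-yl)hexan-2-yl]oxy}triethylsilane, via aryllithium 18 (not isolated)
Conditions: n-BuLi, THF, −78 to 0 °C; then BrCl2C–CCl2Br, −78 °C
Reagents that add atoms: 1,2-dibromo-1,1,2,2-tetrachloroethane, BrC(Cl)(Cl)C(Cl)(Cl)Br
Why: directed ortho-metalation at the only remaining kind of ring C–H (two positions equivalent by symmetry, each between OMOM and OMe) and bromination of the aryllithium; the bromine marks the carbon that will carry C4.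

Step 11
Reactants: 19 {[(5R)-6-[3-bromo-4-methoxy-2,6-bis(MOMO)phenyl]-2-methyl-5-(prop-1-en-2-yl)hexan-2-yl]oxy}triethylsilane
Product: 21 4-bromo-5-methoxy-2-[(2R)-5-methyl-2-(prop-1-en-2-yl)-5-(TESO)hexyl]benzene-1,3-diol, via bis(trimethylsilyl) aryl ether 20 (not isolated)
Conditions: Me3SiOTf, 2,2'-bipyridyl, MeCN, 0 °C to rt; then H2O
Reagents that add atoms: none
Why: cleavage of aromatic MOM ethers by a silyl triflate/2,2'-bipyridyl pair runs through the aryl trimethylsilyl ethers under buffered non-protic conditions, so the tertiary TES ether, the isopropenyl group and the aryl bromide should survive; water then hydrolyses the labile aryl TMS ethers.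

Step 12
Reactants: 21 4-bromo-5-methoxy-2-[(2R)-5-methyl-2-(prop-1-en-2-yl)-5-(TESO)hexyl]benzene-1,3-diol
Product: 22 2-bromo-5-(TBSO)-3-methoxy-6-[(2R)-5-methyl-2-(prop-1-en-2-yl)-5-(TESO)hexyl]phenol
Conditions: TBSCl (1 equiv), imidazole, DMF, −20 to 0 °C
Reagents that add atoms: tert-butyldimethylsilyl chloride, CC(C)(C)[Si](C)(C)Cl
Why: steric differentiation in silylation: the phenol flanked by CH2 and H should react, while the phenol flanked by CH2 and bromine is too hindered for the bulky chlorosilane at low temperature.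

Step 13
Reactants: 23 4-hydroxy-2-methoxybenzoic acid
Product: 25 4-(TBSO)-2-methoxybenzoic acid, via silyl ester 24 (not isolated)
Conditions: TBSCl (2.2 equiv), imidazole, DMF, rt; then AcOH, THF, H2O, rt
Reagents that add atoms: tert-butyldimethylsilyl chloride, CC(C)(C)[Si](C)(C)Cl
Why: silylation of phenol and acid followed by selective hydrolysis of the far more labile silyl ester.

Step 14
Reactants: 22 2-bromo-5-(TBSO)-3-methoxy-6-[(2R)-5-methyl-2-(prop-1-en-2-yl)-5-(TESO)hexyl]phenol; 25 4-(TBSO)-2-methoxybenzoic acid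
Product: 27 2-bromo-5-(TBSO)-3-methoxy-6-[(2R)-5-methyl-2-(prop-1-en-2-yl)-5-(TESO)hexyl]phenyl 4-(TBSO)-2-methoxybenzoate, via acid chloride 26 (not isolated)
Conditions: 25, (COCl)2, DMF (cat.), CH2Cl2, 0 °C to rt, evaporation; then 22, Et3N, DMAP (cat.), CH2Cl2, 0 °C to rt
Reagents that add atoms: none
Why: acid chloride formation under Vilsmeier catalysis and DMAP-catalysed acylation of the hindered phenol give the aryl ester that carries ring B and the future C2.

Step 15
Reactants: 27 2-bromo-5-(TBSO)-3-methoxy-6-[(2R)-5-methyl-2-(prop-1-en-2-yl)-5-(TESO)hexyl]phenyl 4-(TBSO)-2-methoxybenzoate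
Product: 28 [4-bromo-3-({1-[4-(TBSO)-2-methoxyphenyl]ethenyl}oxy)-5-methoxy-2-[(2R)-5-methyl-2-(prop-1-en-2-yl)-5-(TESO)hexyl]phenoxy](tert-butyl)dimethylsilane
Conditions: Cp2Ti(μ-CH2)(μ-Cl)AlMe2, pyridine, toluene/THF, −40 °C to rt; aq. NaOH quench, basic Al2O3
Reagents that add atoms: Tebbe reagent Cp2Ti(μ-CH2)(μ-Cl)AlMe2, C[Al](C)C[Ti](Cl)(C1C=CC=C1)C1C=CC=C1
Why: Tebbe methylenation converts the aryl ester carbonyl into the 1-arylvinyl ether (C2=C3) through an oxatitanacyclobutane, as known for aryl benzoates; aryl bromide and silyl ethers are inert and the basic work-up protects the acid-sensitive enol ether.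

Step 16
Reactants: 28 [4-bromo-3-({1-[4-(TBSO)-2-methoxyphenyl]ethenyl}oxy)-5-methoxy-2-[(2R)-5-methyl-2-(prop-1-en-2-yl)-5-(TESO)hexyl]phenoxy](tert-butyl)dimethylsilane
Product: 30 4-(TBSO)-2-({1-[4-(TBSO)-2-methoxyphenyl]ethenyl}oxy)-6-methoxy-3-[(2R)-5-methyl-2-(prop-1-en-2-yl)-5-(TESO)hexyl]benzaldehyde, via aryllithium 29 (not isolated)
Conditions: t-BuLi (2 equiv), Et2O, −78 °C; then DMF, −78 to 0 °C; H2O
Reagents that add atoms: N,N-dimethylformamide, CN(C)C=O
Why: bromine–lithium exchange at −78 °C is faster than any attack on the enol ether, and formylation of the aryllithium with DMF delivers the aldehyde carbon (C4).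

Step 17
Reactants: 30 4-(TBSO)-2-({1-[4-(TBSO)-2-methoxyphenyl]ethenyl}oxy)-6-methoxy-3-[(2R)-5-methyl-2-(prop-1-en-2-yl)-5-(TESO)hexyl]benzaldehyde
Product: 31 (2S)-7-(TBSO)-2-[4-(TBSO)-2-methoxyphenyl]-5-methoxy-8-[(2R)-5-methyl-2-(prop-1-en-2-yl)-5-(TESO)hexyl]-2,3-dihydro-4H-chromen-4-one
Conditions: [Rh(cod)Cl]2 (cat.), MeO-BIPHEP (cat., using the enantiomer that gives 31), Na[B(3,5-(CF3)2C6H3)4] (cat.), degassed THF, 60 °C
Reagents that add atoms: none
Why: Proposed new method: the aldehyde C–H of 30 adds oxidatively to the cationic monovalent rhodium bisphosphine complex to give an acyl rhodium hydride (trivalent rhodium), the enol ether C2=C3 inserts into Rh–H with hydride going to C2 and rhodium to the terminal C3, and C–C reductive elimination from the seven-membered acyl alkyl rhodacycle forms C3–C4 and releases 31; the closest known reaction type is the Rh/bisphosphine-catalysed enantioselective endo hydroacylation of 1,1-disubstituted alkenes (2-(1-substituted vinyl)benzaldehydes to 3-substituted indanones, N-(1-substituted vinyl)indole-2-carbaldehydes to β-substituted cyclic ketones), which has not been run on aryl 1-arylvinyl ethers of salicylaldehydes. Ring C closes in a formal 6-endo-trig mode, and the alkene has no allylic hydrogen that could lead to isomerisation. The C2 stereocentre is set in the hydride insertion under control of the axially chiral bisphosphine, which has to deliver hydride to the Re face of C2 to give 2S; the remote side-chain centre is too far away to interfere. The step needs endo over exo regiochemistry (exo insertion would end in a 2-aryl-2-methylbenzofuran-3-one), which should be secured by the fully substituted C2 with its ortho-methoxyaryl group, since rhodium avoids a tertiary alkyl and a reductive elimination that forms a quaternary centre. It also needs insertion to outrun decarbonylation, which the two ortho oxygen substituents of the aldehyde (the C5 methoxy group and O1) should help by chelating the acyl rhodium hydride, while the isopropenyl group cannot reach the metal in a ring of reasonable size.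

Step 18
Reactants: 31 (2S)-7-(TBSO)-2-[4-(TBSO)-2-methoxyphenyl]-5-methoxy-8-[(2R)-5-methyl-2-(prop-1-en-2-yl)-5-(TESO)hexyl]-2,3-dihydro-4H-chromen-4-one
Product: 32 (2S)-7-hydroxy-2-(4-hydroxy-2-methoxyphenyl)-8-[(2R)-5-hydroxy-5-methyl-2-(prop-1-en-2-yl)hexyl]-5-methoxy-2,3-dihydro-4H-chromen-4-one
Conditions: Bu4NF, AcOH (1:1), THF, 0 °C to rt
Reagents that add atoms: none
Why: fluoride cleaves the two aryl TBS ethers and the tertiary TES ether, and the AcOH buffer keeps the medium non-basic so that the flavanone should not open to the chalcone and C2 should not epimerise.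

**Compound list**

1 | (4S)-4-benzyl-1,3-oxazolidin-2-one | O=C1OC[C@H](Cc2ccccc2)N1 | starting material
2 | 3-methylbut-2-enoyl chloride | CC(C)=CC(=O)Cl | starting material
3 | N-lithio (4S)-4-benzyl-1,3-oxazolidin-2-one | [Li]N1C(=O)OC[C@@H]1Cc1ccccc1 | intermediate
4 | (4S)-4-benzyl-3-(3-methylbut-2-enoyl)-1,3-oxazolidin-2-one | CC(C)=CC(=O)N1C(=O)OC[C@@H]1Cc1ccccc1 | intermediate
5 | 1-bromo-3-methylbut-2-ene | CC(C)=CCBr | starting material
6 | sodium (Z)-dienolate of 4 | C=C(C)/C=C(\[O-])N1C(=O)OC[C@@H]1Cc1ccccc1.[Na+] | intermediate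
7 | (4S)-4-benzyl-3-[(2S)-5-methyl-2-(prop-1-en-2-yl)hex-4-enoyl]-1,3-oxazolidin-2-one | C=C(C)[C@H](CC=C(C)C)C(=O)N1C(=O)OC[C@@H]1Cc1ccccc1 | intermediate
8 | (4S)-4-benzyl-3-{(2S)-2-[(3,3-dimethyloxiran-2-yl)methyl]-3-methylbut-3-enoyl}-1,3-oxazolidin-2-one (both oxirane epimers) | C=C(C)[C@H](CC1OC1(C)C)C(=O)N1C(=O)OC[C@@H]1Cc1ccccc1 | intermediate
9 | (2S)-5-methyl-2-(prop-1-en-2-yl)hexane-1,5-diol | C=C(C)[C@H](CCC(C)(C)O)CO | intermediate
10 | (5S)-6-iodo-2-methyl-5-(prop-1-en-2-yl)hexan-2-ol | C=C(C)[C@H](CCC(C)(C)O)CI | intermediate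
11 | triethyl{[(5S)-6-iodo-2-methyl-5-(prop-1-en-2-yl)hexan-2-yl]oxy}silane | C=C(C)[C@H](CCC(C)(C)O[Si](CC)(CC)CC)CI | intermediate
12 | 5-methoxybenzene-1,3-diol | COc1cc(O)cc(O)c1 | starting material
13 | 1-methoxy-3,5-bis(methoxymethoxy)benzene | COCOc1cc(OC)cc(OCOC)c1 | intermediate
14 | [4-methoxy-2,6-bis(methoxymethoxy)phenyl]lithium | COCOc1cc(OC)cc(OCOC)c1[Li] | intermediate
15 | 2-iodo-5-methoxy-1,3-bis(methoxymethoxy)benzene | COCOc1cc(OC)cc(OCOC)c1I | intermediate
16 | [(2S)-5-methyl-2-(prop-1-en-2-yl)-5-(TESO)hexyl]zinc iodide | C=C(C)[C@H](CCC(C)(C)O[Si](CC)(CC)CC)C[Zn]I | intermediate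
17 | triethyl{[(5R)-6-[4-methoxy-2,6-bis(MOMO)phenyl]-2-methyl-5-(prop-1-en-2-yl)hexan-2-yl]oxy}silane | C=C(C)[C@H](CCC(C)(C)O[Si](CC)(CC)CC)Cc1c(OCOC)cc(OC)cc1OCOC | intermediate
18 | aryllithium of 17, lithiated between OMOM and OMe | C=C(C)[C@H](CCC(C)(C)O[Si](CC)(CC)CC)Cc1c(OCOC)c([Li])c(OC)cc1OCOC | intermediate
19 | {[(5R)-6-[3-bromo-4-methoxy-2,6-bis(MOMO)phenyl]-2-methyl-5-(prop-1-en-2-yl)hexan-2-yl]oxy}triethylsilane | C=C(C)[C@H](CCC(C)(C)O[Si](CC)(CC)CC)Cc1c(OCOC)c(Br)c(OC)cc1OCOC | intermediate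
20 | bis(trimethylsilyl) ether of 21 | C=C(C)[C@H](CCC(C)(C)O[Si](CC)(CC)CC)Cc1c(O[Si](C)(C)C)c(Br)c(OC)cc1O[Si](C)(C)C | intermediate
21 | 4-bromo-5-methoxy-2-[(2R)-5-methyl-2-(prop-1-en-2-yl)-5-(TESO)hexyl]benzene-1,3-diol | C=C(C)[C@H](CCC(C)(C)O[Si](CC)(CC)CC)Cc1c(O)c(Br)c(OC)cc1O | intermediate
22 | 2-bromo-5-(TBSO)-3-methoxy-6-[(2R)-5-methyl-2-(prop-1-en-2-yl)-5-(TESO)hexyl]phenol | C=C(C)[C@H](CCC(C)(C)O[Si](CC)(CC)CC)Cc1c(O)c(Br)c(OC)cc1O[Si](C)(C)C(C)(C)C | intermediate
23 | 4-hydroxy-2-methoxybenzoic acid | COc1cc(O)ccc1C(=O)O | starting material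
24 | tert-butyldimethylsilyl 4-(TBSO)-2-methoxybenzoate | COc1cc(O[Si](C)(C)C(C)(C)C)ccc1C(=O)O[Si](C)(C)C(C)(C)C | intermediate
25 | 4-(TBSO)-2-methoxybenzoic acid | COc1cc(O[Si](C)(C)C(C)(C)C)ccc1C(=O)O | intermediate
26 | 4-(TBSO)-2-methoxybenzoyl chloride | COc1cc(O[Si](C)(C)C(C)(C)C)ccc1C(=O)Cl | intermediate
27 | 2-bromo-5-(TBSO)-3-methoxy-6-[(2R)-5-methyl-2-(prop-1-en-2-yl)-5-(TESO)hexyl]phenyl 4-(TBSO)-2-methoxybenzoate | C=C(C)[C@H](CCC(C)(C)O[Si](CC)(CC)CC)Cc1c(OC(=O)c2ccc(O[Si](C)(C)C(C)(C)C)cc2OC)c(Br)c(OC)cc1O[Si](C)(C)C(C)(C)C | intermediate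
28 | [4-bromo-3-({1-[4-(TBSO)-2-methoxyphenyl]ethenyl}oxy)-5-methoxy-2-[(2R)-5-methyl-2-(prop-1-en-2-yl)-5-(TESO)hexyl]phenoxy](tert-butyl)dimethylsilane | C=C(C)[C@H](CCC(C)(C)O[Si](CC)(CC)CC)Cc1c(OC(=C)c2ccc(O[Si](C)(C)C(C)(C)C)cc2OC)c(Br)c(OC)cc1O[Si](C)(C)C(C)(C)C | intermediate
29 | aryllithium from 28 by Br/Li exchange | C=C(C)[C@H](CCC(C)(C)O[Si](CC)(CC)CC)Cc1c(OC(=C)c2ccc(O[Si](C)(C)C(C)(C)C)cc2OC)c([Li])c(OC)cc1O[Si](C)(C)C(C)(C)C | intermediate
30 | 4-(TBSO)-2-({1-[4-(TBSO)-2-methoxyphenyl]ethenyl}oxy)-6-methoxy-3-[(2R)-5-methyl-2-(prop-1-en-2-yl)-5-(TESO)hexyl]benzaldehyde | C=C(C)[C@H](CCC(C)(C)O[Si](CC)(CC)CC)Cc1c(OC(=C)c2ccc(O[Si](C)(C)C(C)(C)C)cc2OC)c(C=O)c(OC)cc1O[Si](C)(C)C(C)(C)C | intermediate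
31 | (2S)-7-(TBSO)-2-[4-(TBSO)-2-methoxyphenyl]-5-methoxy-8-[(2R)-5-methyl-2-(prop-1-en-2-yl)-5-(TESO)hexyl]-2,3-dihydro-4H-chromen-4-one | C=C(C)[C@H](CCC(C)(C)O[Si](CC)(CC)CC)Cc1c(O[Si](C)(C)C(C)(C)C)cc(OC)c2c1O[C@H](c1ccc(O[Si](C)(C)C(C)(C)C)cc1OC)CC2=O | intermediate
32 | (2S)-7-hydroxy-2-(4-hydroxy-2-methoxyphenyl)-8-[(2R)-5-hydroxy-5-methyl-2-(prop-1-en-2-yl)hexyl]-5-methoxy-2,3-dihydro-4H-chromen-4-one | C=C(C)[C@H](CCC(C)(C)O)Cc1c(O)cc(OC)c2c1O[C@H](c1ccc(O)cc1OC)CC2=O | target

**Step count and risks**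

Total step count: 18. Longest linear sequence: 15 steps (steps 1–6, 9–12, 14–18).

Steps most likely to fail:

1. Step 17 (proposed new method). What may go wrong: decarbonylation of the acyl rhodium hydride before alkene insertion, hydride insertion with the opposite regiochemistry leading to five-membered ring closure, or poor facial selectivity. Fallback by known chemistry, with the C2–aryl bond made last. It sets out from 22: deprotonation with n-BuLi, Br/Li exchange with t-BuLi and acylation with N-methoxy-N-methylacetamide should give 1-{4-(TBSO)-2-hydroxy-6-methoxy-3-[(2R)-5-methyl-2-(prop-1-en-2-yl)-5-(TESO)hexyl]phenyl}ethan-1-one F1. Heating with N,N-dimethylformamide dimethyl acetal in toluene should give the enaminone (2E)-1-{4-(TBSO)-2-hydroxy-6-methoxy-3-[(2R)-5-methyl-2-(prop-1-en-2-yl)-5-(TESO)hexyl]phenyl}-3-(dimethylamino)prop-2-en-1-one F2, which should close with pyridinium p-toluenesulfonate to the chromone 7-(TBSO)-5-methoxy-8-[(2R)-5-methyl-2-(prop-1-en-2-yl)-5-(TESO)hexyl]-4H-chromen-4-one F3. Rh-catalysed asymmetric 1,4-addition of (4-hydroxy-2-methoxyphenyl)boronic acid ([Rh(OH)(cod)]2, electron-poor chiral biaryl bisphosphine, toluene/H2O) should give (2S)-7-(TBSO)-2-(4-hydroxy-2-methoxyphenyl)-5-methoxy-8-[(2R)-5-methyl-2-(prop-1-en-2-yl)-5-(TESO)hexyl]-2,3-dihydro-4H-chromen-4-one F4. Desilylation under the conditions of step 18 brings the route back at 32.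

2. Step 12. What may go wrong: insufficient discrimination between the two phenols, with silylation at the hindered oxygen or at both. Fallback by over-acylation and selective deacylation. It sets out from 21, which is acylated on both phenols with an excess of acid chloride 26 (Et3N, DMAP) to 4-bromo-5-methoxy-2-[(2R)-5-methyl-2-(prop-1-en-2-yl)-5-(TESO)hexyl]-1,3-phenylene bis[4-(TBSO)-2-methoxybenzoate] F5. The ester on the less hindered oxygen (flanked by CH2 and H) is then removed by aminolysis with n-BuNH2 in THF at 0 °C to give 2-bromo-5-hydroxy-3-methoxy-6-[(2R)-5-methyl-2-(prop-1-en-2-yl)-5-(TESO)hexyl]phenyl 4-(TBSO)-2-methoxybenzoate F6. Silylation with TBSCl/imidazole brings the route back at 27.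

3. Step 9. What may go wrong: incomplete zinc insertion, protodezincation, or slow transmetalation and β-hydride elimination at the doubly ortho-substituted aryl iodide. Fallback with reversed polarity (aryl nucleophile, alkyl electrophile). It sets out from 13, which is lithiated to 14 as in step 8 and converted with CuI (0.5 equiv) into lithium bis[4-methoxy-2,6-bis(methoxymethoxy)phenyl]cuprate F7. SN2 alkylation of this cuprate with iodide 11 (THF, −20 °C to rt) brings the route back at 17 and bypasses 15 and the organozinc.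

Further compounds
F1 | step 17 | 1-{4-(TBSO)-2-hydroxy-6-methoxy-3-[(2R)-5-methyl-2-(prop-1-en-2-yl)-5-(TESO)hexyl]phenyl}ethan-1-one | C=C(C)[C@H](CCC(C)(C)O[Si](CC)(CC)CC)Cc1c(O)c(C(C)=O)c(OC)cc1O[Si](C)(C)C(C)(C)C
F2 | step 17 | (2E)-1-{4-(TBSO)-2-hydroxy-6-methoxy-3-[(2R)-5-methyl-2-(prop-1-en-2-yl)-5-(TESO)hexyl]phenyl}-3-(dimethylamino)prop-2-en-1-one | C=C(C)[C@H](CCC(C)(C)O[Si](CC)(CC)CC)Cc1c(O)c(C(=O)/C=C/N(C)C)c(OC)cc1O[Si](C)(C)C(C)(C)C
F3 | step 17 | 7-(TBSO)-5-methoxy-8-[(2R)-5-methyl-2-(prop-1-en-2-yl)-5-(TESO)hexyl]-4H-chromen-4-one | C=C(C)[C@H](CCC(C)(C)O[Si](CC)(CC)CC)Cc1c(O[Si](C)(C)C(C)(C)C)cc(OC)c2c1OC=CC2=O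
F4 | step 17 | (2S)-7-(TBSO)-2-(4-hydroxy-2-methoxyphenyl)-5-methoxy-8-[(2R)-5-methyl-2-(prop-1-en-2-yl)-5-(TESO)hexyl]-2,3-dihydro-4H-chromen-4-one | C=C(C)[C@H](CCC(C)(C)O[Si](CC)(CC)CC)Cc1c(O[Si](C)(C)C(C)(C)C)cc(OC)c2c1O[C@H](c1ccc(O)cc1OC)CC2=O
F5 | step 12 | 4-bromo-5-methoxy-2-[(2R)-5-methyl-2-(prop-1-en-2-yl)-5-(TESO)hexyl]-1,3-phenylene bis[4-(TBSO)-2-methoxybenzoate] | C=C(C)[C@H](CCC(C)(C)O[Si](CC)(CC)CC)Cc1c(OC(=O)c2ccc(O[Si](C)(C)C(C)(C)C)cc2OC)c(Br)c(OC)cc1OC(=O)c1ccc(O[Si](C)(C)C(C)(C)C)cc1OC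
F6 | step 12 | 2-bromo-5-hydroxy-3-methoxy-6-[(2R)-5-methyl-2-(prop-1-en-2-yl)-5-(TESO)hexyl]phenyl 4-(TBSO)-2-methoxybenzoate | C=C(C)[C@H](CCC(C)(C)O[Si](CC)(CC)CC)Cc1c(OC(=O)c2ccc(O[Si](C)(C)C(C)(C)C)cc2OC)c(Br)c(OC)cc1O
F7 | step 9 | lithium bis[4-methoxy-2,6-bis(methoxymethoxy)phenyl]cuprate | [Li+].COCOc1cc(OC)cc(OCOC)c1[Cu-]c1c(OCOC)cc(OC)cc1OCOC
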